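**Strategy.** The δ-lactone (O1, C2=O, C3, C4, C5, C6) is cut at C2–C3 and at the ring-fusion bond C4–C5. C4–C5 lies between two sp2 carbons, lactone C3 and the methylidene-bearing carbon of the nine-membered ring, so it is the σ-bond of a hidden 1,5-diene. One operation makes both bonds: an anionic oxy-Cope rearrangement of an acyclic 1,5-dien-3-ol bearing an allylic methyl carbonate forms C4–C5 through a chair, sets both ring-fusion centres and unveils the exocyclic methylene; the aldehyde enolate thus released attacks the carbonate and closes C2–C3. Side chain (Nozaki–Hiyama–Kishi), nine-membered ring (metathesis) and epoxide (hydroxyl-directed) follow.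

Key step: step 8

Remark: (S)-(+)-linalool is taken as purchasable in enantiopure form, and in step 6 the antipode of the ligand QuinoxP* is the one that delivers the (2S)-boronate 8.

Step 1
Reactants: 1 (S)-linalool
Product: 2 (S)-linalool triethylsilyl ether
Conditions: TESOTf, 2,6-lutidine, CH2Cl2, −78 → 0 °C
Reagents that add atoms: triethylsilyl trifluoromethanesulfonate, CC[Si](CC)(CC)OS(=O)(=O)C(F)(F)F
Why: Silylation of a hindered tertiary alcohol with a silyl triflate masks the hydroxyl, which would otherwise add to the enal of step 3 (oxa-Michael) and be deprotonated in step 8; the carbinol stereocentre from the chiral pool is untouched.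

Step 2
Reactants: 2 (S)-linalool triethylsilyl ether
Product: 3 (4S)-4-methyl-4-(triethylsilyloxy)hex-5-enal
Conditions: O3, CH2Cl2, pyridine, −78 °C (Sudan red 7B end point); then Me2S
Reagents that add atoms: ozone, [O-][O+]=O
Why: Chemoselective ozonolysis, because the electron-rich trisubstituted alkene should react far faster than the vinyl group beside the silyloxy-bearing quaternary carbon.

Step 3
Reactants: 3 (4S)-4-methyl-4-(triethylsilyloxy)hex-5-enal
Product: 4 (2E,6S)-enal
Conditions: Ph3P=CHCHO, toluene, 90 °C
Reagents that add atoms: (triphenylphosphoranylidene)acetaldehyde, O=CC=P(c1ccccc1)(c1ccccc1)c1ccccc1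
Why: Wittig olefination with a stabilised ylide should give the (E)-enal by two-carbon homologation.

Step 4
Reactants: 5 but-2-yne-1,4-diol
Product: 6 (2E)-2-allylbut-2-ene-1,4-diol
Conditions: allylMgBr (4 equiv), CuI (10 mol %), THF, −20 °C → rt; then 1 M HCl, 0 °C
Reagents that add atoms: allylmagnesium bromide, C=CC[Mg]Br
Why: Anti-carbomagnesiation of a propargylic alkoxide: allyl adds to one alkyne carbon, magnesium is held cis to the CH2O of that carbon by chelation, and protonation gives the E diol; the two alkoxides are poor leaving groups, so no allene should form.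

Step 5
Reactants: 6 (2E)-2-allylbut-2-ene-1,4-diol
Product: 7 bis(methyl carbonate) of 6
Conditions: ClCO2Me, pyridine, CH2Cl2, 0 °C
Reagents that add atoms: methyl chloroformate, COC(=O)Cl
Why: Acylation of both primary allylic alcohols; one carbonate serves as the leaving group of step 6 and the other is carried on as the acyl donor of step 8, so the two hydroxyls need not be told apart.

Step 6
Reactants: 7 bis(methyl carbonate)
Product: 8 (2S)-α-substituted allylboronate
Conditions: Cu(OtBu) (5 mol %), QuinoxP* (5 mol %), B2pin2, THF, 0 °C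
Reagents that add atoms: bis(pinacolato)diboron, CC1(C)OB(OC1(C)C)B1OC(C)(C)C(C)(C)O1
Why: Copper-catalysed enantioselective γ-selective (SN2′) allylic borylation: the boryl copper species adds across the alkene with boron on the less substituted CH carbon, the carbonate on the CH2 at the allyl-bearing carbon is eliminated (the other SN2′ mode would need boron at the fully substituted carbon), and the chiral bisphosphine selects the alkene face that gives the (S) C–B centre.

Step 7
Reactants: 4 (2E,6S)-enal, 8 (2S)-allylboronate
Product: 9 (2Z,5R,6E,10S)-dienol carbonate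
Conditions: toluene, 25 → 40 °C; then H2O
Reagents that add atoms: none
Why: Allylboration of the aldehyde (1,2-addition) through a closed chair in which the alkenyl group of the enal is equatorial and the CH2OCO2Me group on the boron-bearing carbon is axial (this avoids the pinacol oxygens and the neighbouring 2-substituent), so the C–B centre is transferred to the (5R)-carbinol and the new trisubstituted alkene is Z.

Step 8
Reactants: 9 (2Z,5R,6E,10S)-dienol carbonate
Product: 12 (3Z,4S,5R)-hydroxymethylidene lactone, via potassium alkoxide 10 (not isolated), via potassium aldehyde enolate 11 (not isolated)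
Conditions: KH (1.5 equiv), 18-crown-6, THF, 0 → 40 °C; then AcOH
Reagents that add atoms: none
Why: KH/18-crown-6 turns the C5 carbinol of 9 into the free potassium alkoxide 10, whose 1,5-diene (C2=C3–C4–C5–C6=C7 of the dodecatriene) undergoes an anionic oxy-Cope [3,3] shift that breaks C4–C5, joins C2 to C7 (the ring-fusion bond, lactone C5–C4), turns the allyl-substituted alkene into the exocyclic methylene and releases aldehyde enolate 11. The enolate carbon of 11 then attacks the methyl carbonate five atoms away and expels methoxide, so that the second bond (lactone C3–C2) and the lactone ring form and the product is drained as the stabilised enolate of the formyl lactone. The closest known reaction types are the anionic oxy-Cope rearrangement of acyclic 1,5-dien-3-olates with trapping of the enolate in the same flask and the Dieckmann-type C-acylation of enolates by carbonates. Only one ring is closed, the δ-lactone, by 6-exo-trig attack of the enolate carbon on the carbonate carbonyl; the sigmatropic step closes no ring. Both new stereocentres arise in the chair transition state, in which the (6E)-alkenyl substituent and the oxido group are equatorial and the CH2OCO2Me group of the (2Z)-alkene is axial, so that the (5R)-carbinol, which is destroyed, transfers its configuration to lactone C4 (S) and C5 (R), the trans ring fusion. The step needs chair over boat, equatorial over axial alkoxide and C- over O-acylation, secured respectively by the open-chain (E,Z)-diene, by the crown-ether-separated alkoxide and by the six- against eight-membered ring that C- and O-attack would form.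

Step 9
Reactants: 12 (3Z,4S,5R)-hydroxymethylidene lactone
Product: 13 desilylated hydroxymethylidene lactone
Conditions: HF·pyridine, pyridine, THF, 0 °C → rt
Reagents that add atoms: none
Why: Fluoride cleavage of the tertiary triethylsilyl ether frees the allylic hydroxyl needed for steps 11 and 15, at a stage where no epoxide or enol triflate is yet present.

Step 10
Reactants: 13 desilylated hydroxymethylidene lactone
Product: 14 (E)-enol triflate
Conditions: PhNTf2, Et3N, DMAP (cat.), CH2Cl2, 0 °C
Reagents that add atoms: N-phenylbis(trifluoromethanesulfonimide), O=S(=O)(N(c1ccccc1)S(=O)(=O)C(F)(F)F)C(F)(F)F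
Why: O-Sulfonylation of the vinylogous acid under non-chelating amine conditions should place the triflate anti to the lactone carbonyl (E), the geometry later handed on to the side chain, while the tertiary alcohol is inert to this reagent.

Step 11
Reactants: 14 (E)-enol triflate
Product: 15 bicyclic (Z)-cyclononene enol triflate
Conditions: second-generation Grubbs catalyst (10 mol %), toluene (1 mM), 80 °C
Reagents that add atoms: none
Why: Ring-closing metathesis of the allyl and vinylcarbinol termini, which the trans-fused lactone holds gauche; the nine-membered ring can only hold the Z alkene, and the 1,1-disubstituted alkene and the electron-poor enol triflate are poor metathesis partners.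

Step 12
Reactants: 16 3-methylbut-2-en-1-ol
Product: 17 (2S)-epoxy alcohol
Conditions: Ti(OiPr)4 (5 mol %), L-(+)-diethyl tartrate (6 mol %), tBuOOH, 4 Å MS, CH2Cl2, −20 °C
Reagents that add atoms: tert-butyl hydroperoxide, CC(C)(C)OO
Why: Sharpless asymmetric epoxidation; with L-(+)-tartrate the oxygen is delivered to the face that gives the (2S)-epoxy alcohol, the same sense as for allyl alcohol and geraniol.

Step 13
Reactants: 17 (2S)-epoxy alcohol
Product: 18 (2R)-epoxy aldehyde
Conditions: Dess–Martin periodinane, pyridine, CH2Cl2, 0 °C; used as a solution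
Reagents that add atoms: none
Why: Mild buffered oxidation of the primary alcohol leaves the epoxide stereocentre intact (the descriptor changes only because the priorities change).

Step 14
Reactants: 15 bicyclic enol triflate, 18 (2R)-epoxy aldehyde
Product: 19 bicyclic epoxy diol
Conditions: CrCl2 (6 equiv), NiCl2 (2 mol %), DMF, 25 °C
Reagents that add atoms: none
Why: Nozaki–Hiyama–Kishi coupling: nickel-catalysed activation of the enol triflate with retention of alkene geometry, transfer to chromium and addition to the aldehyde, where Felkin–Anh attack anti to the epoxide C–O bond should give the anti (erythro) epoxy alcohol, i.e. the (S) carbinol.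

Step 15
Reactants: 19 bicyclic epoxy diol
Product: 20 CNP0147265.1
Conditions: VO(acac)2 (5 mol %), tBuOOH, CH2Cl2, 0 °C
Reagents that add atoms: tert-butyl hydroperoxide, CC(C)(C)OO
Why: Vanadium-catalysed hydroxyl-directed epoxidation: the tertiary allylic alcohol delivers the oxygen to the syn face of the ring Z alkene (cis epoxy alcohol, 5R,6R), while the methylidene group and the electron-poor alkylidene lactone are not addressed.

Compound list
1 | (3S)-3,7-dimethylocta-1,6-dien-3-ol, (S)-(+)-linalool | C=C[C@@](C)(O)CCC=C(C)C | starting material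
2 | triethyl{[(3S)-3,7-dimethylocta-1,6-dien-3-yl]oxy}silane | C=C[C@@](C)(O[Si](CC)(CC)CC)CCC=C(C)C | intermediate
3 | (4S)-4-methyl-4-[(triethylsilyl)oxy]hex-5-enal | C=C[C@@](C)(O[Si](CC)(CC)CC)CCC=O | intermediate
4 | (2E,6S)-6-methyl-6-[(triethylsilyl)oxy]octa-2,7-dienal | C=C[C@@](C)(O[Si](CC)(CC)CC)CC/C=C/C=O | intermediate
5 | but-2-yne-1,4-diol | OCC#CCO | starting material
6 | (2E)-2-(prop-2-en-1-yl)but-2-ene-1,4-diol | OC/C(CC=C)=C/CO | intermediate
7 | dimethyl (2E)-2-(prop-2-en-1-yl)but-2-ene-1,4-diyl biscarbonate | COC(=O)OC/C(CC=C)=C/COC(=O)OC | intermediate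
8 | methyl [(2S)-3-methylidene-2-(4,4,5,5-tetramethyl-1,3,2-dioxaborolan-2-yl)hex-5-en-1-yl] carbonate | C=CCC(=C)[C@@H](COC(=O)OC)B1OC(C)(C)C(C)(C)O1 | intermediate
9 | methyl [(2Z,5R,6E,10S)-5-hydroxy-10-methyl-3-(prop-2-en-1-yl)-10-[(triethylsilyl)oxy]dodeca-2,6,11-trien-1-yl] carbonate | C=C[C@@](C)(O[Si](CC)(CC)CC)CC/C=C/[C@H](O)C/C(CC=C)=C\COC(=O)OC | intermediate
10 | potassium (2Z,5R,6E,10S)-1-[(methoxycarbonyl)oxy]-10-methyl-3-(prop-2-en-1-yl)-10-[(triethylsilyl)oxy]dodeca-2,6,11-trien-5-olate | C=C[C@@](C)(O[Si](CC)(CC)CC)CC/C=C/[C@H]([O-])C/C(CC=C)=C\COC(=O)OC.[K+] | intermediate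
11 | potassium (1E,3S,4R)-4-{[(methoxycarbonyl)oxy]methyl}-5-methylidene-3-{(3S)-3-methyl-3-[(triethylsilyl)oxy]pent-4-en-1-yl}octa-1,7-dien-1-olate | C=C[C@@](C)(O[Si](CC)(CC)CC)CC[C@H](/C=C/[O-])[C@@H](COC(=O)OC)C(=C)CC=C.[K+] | intermediate
12 | (3Z,4S,5R)-3-(hydroxymethylidene)-4-{(3S)-3-methyl-3-[(triethylsilyl)oxy]pent-4-en-1-yl}-5-(penta-1,4-dien-2-yl)oxan-2-one | C=C[C@@](C)(O[Si](CC)(CC)CC)CC[C@@H]1/C(=C/O)C(=O)OC[C@H]1C(=C)CC=C | intermediate
13 | (3Z,4S,5R)-4-[(3S)-3-hydroxy-3-methylpent-4-en-1-yl]-3-(hydroxymethylidene)-5-(penta-1,4-dien-2-yl)oxan-2-one | C=C[C@@](C)(O)CC[C@@H]1/C(=C/O)C(=O)OC[C@H]1C(=C)CC=C | intermediate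
14 | (E)-[(4S,5R)-4-[(3S)-3-hydroxy-3-methylpent-4-en-1-yl]-2-oxo-5-(penta-1,4-dien-2-yl)oxan-3-ylidene]methyl trifluoromethanesulfonate | C=C[C@@](C)(O)CC[C@@H]1/C(=C\OS(=O)(=O)C(F)(F)F)C(=O)OC[C@H]1C(=C)CC=C | intermediate
15 | (E)-[(1S,4S,5Z,9R)-4-hydroxy-4-methyl-8-methylidene-12-oxo-11-oxabicyclo[7.4.0]tridec-5-en-13-ylidene]methyl trifluoromethanesulfonate | C=C1C/C=C\[C@@](C)(O)CC[C@@H]2/C(=C\OS(=O)(=O)C(F)(F)F)C(=O)OC[C@@H]12 | intermediate
16 | 3-methylbut-2-en-1-ol | CC(C)=CCO | starting material
17 | [(2S)-3,3-dimethyloxiran-2-yl]methanol | OC[C@@H]1OC1(C)C | intermediate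
18 | (2R)-3,3-dimethyloxirane-2-carbaldehyde | O=C[C@@H]1OC1(C)C | intermediate
19 | (1S,4S,5Z,9R,13E)-13-{(2S)-2-[(2S)-3,3-dimethyloxiran-2-yl]-2-hydroxyethylidene}-4-hydroxy-4-methyl-8-methylidene-11-oxabicyclo[7.4.0]tridec-5-en-12-one | C=C1C/C=C\[C@@](C)(O)CC[C@@H]2/C(=C\[C@H](O)[C@@H]3OC3(C)C)C(=O)OC[C@@H]12 | intermediate
20 | CNP0147265.1, (1S,4S,5R,6R,9R,13E)-5,6-epoxy-13-{(2S)-2-[(2S)-3,3-dimethyloxiran-2-yl]-2-hydroxyethylidene}-4-hydroxy-4-methyl-8-methylidene-11-oxabicyclo[7.4.0]tridecan-12-one | C=C1C[C@H]2O[C@H]2[C@@](C)(O)CC[C@@H]2/C(=C\[C@H](O)[C@@H]3OC3(C)C)C(=O)OC[C@@H]12 | target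

Total step count: 15. Longest linear sequence: 10 steps (steps 1–3, 7–11, 14 and 15).

Steps most likely to fail

Step 8. The alkoxide may pick up the carbonate (transfer through an eight-membered cyclic carbonate), it may fragment by retro-allylation, or a boat or axial-alkoxide transition state may erode the configuration of the ring fusion. The fallback sets out from 9 and makes the two bonds in separate operations. The carbonate is removed (K2CO3, MeOH) to give the diol F1. Its bis-alkoxide (KH, 18-crown-6, THF) undergoes the same oxy-Cope rearrangement, and after protonation the hydroxy aldehyde closes to the lactol F2. Oxidation (Ag2CO3 on Celite, benzene, reflux) gives the lactone F3, whose carbonyl carbon now stems from the enal. Claisen formylation (NaH, HCO2Et, THF) supplies the hydroxymethylidene carbon and returns to the route at 12.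

Step 11. Closure of the strained nine-membered ring may lose to oligomerisation, or the exocyclic methylene may be drawn into a seven-membered ring. The fallback sets out from 9 and inverts the order of ring formation. Metathesis of 9 (second-generation Grubbs catalyst, high dilution) should close the less strained eleven-membered ring of the cycloundecadienol carbonate F4, of which the (9Z) isomer is carried on. The conditions of step 8 then contract this ring across the diene to the bicyclic silyl ether F5. Desilylation (HF·pyridine) gives the bicyclic hydroxymethylidene lactone F6, and triflation as in step 10 returns to the route at 15.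

Step 6. Enantio-induction on the E-trisubstituted allylic carbonate may be insufficient, which would pass into the carbinol of 9 and then into the ring fusion. The fallback sets out from 7 and fixes that carbinol by reagent control instead. Borylation with an achiral catalyst (CuCl, Xantphos, KOtBu, B2pin2) gives the racemic boronate F7. Allylboration of 4 as in step 7 gives the (2Z)-dienol carbonate as a mixture of C5 epimers F8. Oxidation with MnO2 gives the dienone F9, and reduction with (S)-2-methyl-CBS-oxazaborolidine and catecholborane (alkenyl as the large group) should return the (5R)-alcohol, that is 9.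

Further compounds
F1 | step 8 | (2Z,5R,6E,10S)-10-methyl-3-(prop-2-en-1-yl)-10-[(triethylsilyl)oxy]dodeca-2,6,11-triene-1,5-diol | C=C[C@@](C)(O[Si](CC)(CC)CC)CC/C=C/[C@H](O)C/C(CC=C)=C\CO
F2 | step 8 | (4R,5R)-4-{(3S)-3-methyl-3-[(triethylsilyl)oxy]pent-4-en-1-yl}-5-(penta-1,4-dien-2-yl)oxan-2-ol (both anomers) | C=C[C@@](C)(O[Si](CC)(CC)CC)CC[C@@H]1CC(O)OC[C@H]1C(=C)CC=C
F3 | step 8 | (4R,5R)-4-{(3S)-3-methyl-3-[(triethylsilyl)oxy]pent-4-en-1-yl}-5-(penta-1,4-dien-2-yl)oxan-2-one | C=C[C@@](C)(O[Si](CC)(CC)CC)CC[C@@H]1CC(=O)OC[C@H]1C(=C)CC=C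
F4 | step 11 | methyl {(2Z)-2-[(3R,4E,8S,9Z)-3-hydroxy-8-methyl-8-[(triethylsilyl)oxy]cycloundeca-4,9-dien-1-ylidene]ethyl} carbonate | COC(=O)OC/C=C1/C/C=C\[C@@](C)(O[Si](CC)(CC)CC)CC/C=C/[C@H](O)C1
F5 | step 11 | (1S,4S,5Z,9R,13Z)-13-(hydroxymethylidene)-4-methyl-8-methylidene-4-[(triethylsilyl)oxy]-11-oxabicyclo[7.4.0]tridec-5-en-12-one | C=C1C/C=C\[C@@](C)(O[Si](CC)(CC)CC)CC[C@@H]2/C(=C/O)C(=O)OC[C@@H]12
F6 | step 11 | (1S,4S,5Z,9R,13Z)-4-hydroxy-13-(hydroxymethylidene)-4-methyl-8-methylidene-11-oxabicyclo[7.4.0]tridec-5-en-12-one | C=C1C/C=C\[C@@](C)(O)CC[C@@H]2/C(=C/O)C(=O)OC[C@@H]12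
F7 | step 6 | racemic methyl [3-methylidene-2-(4,4,5,5-tetramethyl-1,3,2-dioxaborolan-2-yl)hex-5-en-1-yl] carbonate | C=CCC(=C)C(COC(=O)OC)B1OC(C)(C)C(C)(C)O1
F8 | step 6 | methyl [(2Z,6E,10S)-5-hydroxy-10-methyl-3-(prop-2-en-1-yl)-10-[(triethylsilyl)oxy]dodeca-2,6,11-trien-1-yl] carbonate, both C5 epimers | C=C[C@@](C)(O[Si](CC)(CC)CC)CC/C=C/C(O)C/C(CC=C)=C\COC(=O)OC
F9 | step 6 | methyl [(2Z,6E,10S)-10-methyl-5-oxo-3-(prop-2-en-1-yl)-10-[(triethylsilyl)oxy]dodeca-2,6,11-trien-1-yl] carbonate | C=C[C@@](C)(O[Si](CC)(CC)CC)CC/C=C/C(=O)C/C(CC=C)=C\COC(=O)OC
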